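The synthesis rests on cutting the bond between C2 of the tetrahydrofuran ring and the ipso carbon of its guaiacyl ring. C2 is an acetal-level carbon flanked by ring oxygen O1, and its aryl group stands trans to the C3 acyloxymethyl and C4 benzyl groups, which are cis to each other. The key step therefore transfers an aryl group from zinc to the O1=C2 oxocarbenium ion of a 2-bromotetrahydrofuran that already carries the 4-(benzyloxy)benzoate and the benzyl side chain; one operation joins the two fragments and sets C2 on the open face. The precursor, a lactol acetate, comes from an epichlorohydrin-derived trans lactone acid by reduction, translactonisation, esterification and partial reduction.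

Key step: step 7

Assumption: the drawn configuration is read as (2R,3S,4S), that is the 2-aryl group trans to the mutually cis C3 and C4 substituents; compounds 1, 2, 4 and 10 are taken as purchasable.

Step 1
Reactants: 1 di-tert-butyl malonate; 2 (S)-epichlorohydrin
Product: 3 tert-butyl (1S,5S)-2-oxo-3-oxabicyclo[3.1.0]hexane-1-carboxylate
Conditions: KOt-Bu, t-BuOH, rt → 50 °C
Reagents that add atoms: none
Why: Malonate alkylation at the epoxide terminus, re-closure of the alkoxide onto the chloromethyl carbon, 3-exo-tet cyclopropanation with inversion and lactonisation (the known malonate/epichlorohydrin cyclopropanation) should give the cis-fused lactone, whose C5 stereocentre derives from 2.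

Step 2
Reactants: 3 tert-butyl (1S,5S)-2-oxo-3-oxabicyclo[3.1.0]hexane-1-carboxylate; 4 1-(benzyloxy)-4-bromo-2-methoxybenzene
Product: 6 tert-butyl (3S,4S)-4-[4-(benzyloxy)-3-methoxybenzyl]-2-oxotetrahydrofuran-3-carboxylate (3,4-trans), via arylmagnesium bromide 5 (not isolated)
Conditions: 4, Mg, THF, rt; then 3, CuI (10 mol%), THF, −30 → 0 °C; 1 M HCl
Reagents that add atoms: none
Why: Copper-catalysed homoconjugate addition of the aryl Grignard reagent should open the doubly activated cyclopropane at its unsubstituted CH2, which leaves the ring stereocentre (C4 of the lactone) untouched, and protonation of the malonate-type enolate gives the thermodynamically preferred 3,4-trans lactone.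

Step 3
Reactants: 6 tert-butyl (3S,4S)-4-[4-(benzyloxy)-3-methoxybenzyl]-2-oxotetrahydrofuran-3-carboxylate
Product: 7 (3R,4S)-4-[4-(benzyloxy)-3-methoxybenzyl]-2-oxotetrahydrofuran-3-carboxylic acid (3,4-trans)
Conditions: CF3CO2H, CH2Cl2, 0 °C → rt
Reagents that add atoms: none
Why: Acidolysis of the tert-butyl ester with loss of isobutene should free the carboxylic acid without opening the lactone or cleaving the aryl benzyl ether, and the acidic C3 centre stays trans.

Step 4
Reactants: 7 (3R,4S)-4-[4-(benzyloxy)-3-methoxybenzyl]-2-oxotetrahydrofuran-3-carboxylic acid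
Product: 9 (3S,4S)-4-[4-(benzyloxy)-3-methoxybenzyl]-3-(hydroxymethyl)dihydrofuran-2(3H)-one (3,4-cis), via hydroxy acid 8 (not isolated)
Conditions: LiBH4, THF, 0 °C → rt; then 2 M HCl, rt
Reagents that add atoms: none
Why: This is the half-ester chemoselectivity of borohydride reduction: LiBH4 should reduce the lactone carbonyl but not the lithium carboxylate, and on acidification the freed C5 hydroxyl lactonises onto the untouched carboxyl (translactonisation), so the unchanged C3 centre ends up with its new CH2OH cis to the C4 benzyl group.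

Step 5
Reactants: 9 (3S,4S)-4-[4-(benzyloxy)-3-methoxybenzyl]-3-(hydroxymethyl)dihydrofuran-2(3H)-one; 10 4-(benzyloxy)benzoyl chloride
Product: 11 {(3S,4S)-4-[4-(benzyloxy)-3-methoxybenzyl]-2-oxotetrahydrofuran-3-yl}methyl 4-(benzyloxy)benzoate (3,4-cis)
Conditions: pyridine, DMAP (cat.), CH2Cl2, 0 °C
Reagents that add atoms: none
Why: DMAP-catalysed acylation of the primary alcohol by the aroyl chloride (nucleophilic acyl substitution) should be fast at 0 °C, and the weak base should leave the cis C3 centre and the β-acyloxy lactone intact.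

Step 6
Reactants: 11 {(3S,4S)-4-[4-(benzyloxy)-3-methoxybenzyl]-2-oxotetrahydrofuran-3-yl}methyl 4-(benzyloxy)benzoate
Product: 13 {(3S,4S)-2-(acetyloxy)-4-[4-(benzyloxy)-3-methoxybenzyl]tetrahydrofuran-3-yl}methyl 4-(benzyloxy)benzoate (both C2 epimers), via lactol ester 12 (not isolated)
Conditions: Sia2BH [bis(3-methylbutan-2-yl)borane], THF, 0 °C → rt; H2O; then Ac2O, pyridine, DMAP (cat.), CH2Cl2, 0 °C
Reagents that add atoms: acetic anhydride, CC(=O)OC(C)=O
Why: Disiamylborane reduces γ-lactones to lactols but leaves carboxylic esters untouched (the chemoselective lactone-to-lactol reduction used on acylated aldonolactones), and acetylation of the crude lactol should give the anomeric acetate as a C2 epimer mixture that the next step erases.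

Step 7
Reactants: 13 {(3S,4S)-2-(acetyloxy)-4-[4-(benzyloxy)-3-methoxybenzyl]tetrahydrofuran-3-yl}methyl 4-(benzyloxy)benzoate; 4 1-(benzyloxy)-4-bromo-2-methoxybenzene
Product: 17 {(2R,3S,4S)-4-[4-(benzyloxy)-3-methoxybenzyl]-2-[4-(benzyloxy)-3-methoxyphenyl]tetrahydrofuran-3-yl}methyl 4-(benzyloxy)benzoate, via bromide 14 (not isolated), via aryllithium 15 (not isolated), via arylzinc bromide 16 (not isolated)
Conditions: 13, Me3SiBr, CH2Cl2, 0 °C, volatiles removed; separately 4, n-BuLi, THF, −78 °C, then ZnBr2; combined in toluene–THF, −40 °C → rt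
Reagents that add atoms: none
Why: Me3SiBr should convert both C2 epimers of acetate 13 into bromide 14, which ionises under the Lewis acidic zinc and lithium bromides to the O1=C2 oxocarbenium ion, in equilibrium with the cis-fused dioxanium ion formed when the carbonyl oxygen of the C3 ester bridges to C2, and arylzinc bromide 16 transfers its aryl group to C2. The closest known reaction type is the transition-metal-free C-arylation of glycosyl bromides by arylzinc reagents used for C-aryl glycosides, an SN1-type substitution of an α-halo ether. No ring is closed. The new stereocentre C2 is set under substrate control: the C3 acyloxymethyl and C4 benzyl groups lie on the same face of the ring and the bridging ester occupies that face too, so the aryl group should enter C2 from the opposite, open face and give the 2,3-trans (2R) product from either epimer of 14. The step needs facial selectivity and aryl transfer to C2 in preference to addition to the ester carbonyl or loss of HBr to the 2,3-dihydrofuran; the low basicity and ester tolerance of the organozinc reagent and the cis C3/C4 arrangement secure this.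

Step 8
Reactants: 17 {(2R,3S,4S)-4-[4-(benzyloxy)-3-methoxybenzyl]-2-[4-(benzyloxy)-3-methoxyphenyl]tetrahydrofuran-3-yl}methyl 4-(benzyloxy)benzoate
Product: 18 agastinol [{(2R,3S,4S)-4-(4-hydroxy-3-methoxybenzyl)-2-(4-hydroxy-3-methoxyphenyl)tetrahydrofuran-3-yl}methyl 4-hydroxybenzoate]
Conditions: H2 (1 atm), Pd/C (10%), EtOAc, rt
Reagents that add atoms: none
Why: Catalytic hydrogenolysis of the three aryl benzyl ethers should be much faster than cleavage of the cyclic benzylic C2–O1 bond under neutral conditions at 1 atm, and the ester and the three stereocentres are untouched.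

Compound list

1 | di-tert-butyl malonate | CC(C)(C)OC(=O)CC(=O)OC(C)(C)C | starting material
2 | (S)-epichlorohydrin | ClC[C@@H]1CO1 | starting material
3 | tert-butyl (1S,5S)-2-oxo-3-oxabicyclo[3.1.0]hexane-1-carboxylate | O=C1OC[C@H]2C[C@@]12C(=O)OC(C)(C)C | intermediate
4 | 1-(benzyloxy)-4-bromo-2-methoxybenzene | COc1cc(Br)ccc1OCc1ccccc1 | starting material
5 | [4-(benzyloxy)-3-methoxyphenyl]magnesium bromide (made in the flask) | COc1cc([Mg]Br)ccc1OCc1ccccc1 | intermediate
6 | tert-butyl (3S,4S)-4-[4-(benzyloxy)-3-methoxybenzyl]-2-oxotetrahydrofuran-3-carboxylate (3,4-trans) | O=C1OC[C@@H](Cc2ccc(OCc3ccccc3)c(OC)c2)[C@@H]1C(=O)OC(C)(C)C | intermediate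
7 | (3R,4S)-4-[4-(benzyloxy)-3-methoxybenzyl]-2-oxotetrahydrofuran-3-carboxylic acid (3,4-trans) | O=C1OC[C@@H](Cc2ccc(OCc3ccccc3)c(OC)c2)[C@@H]1C(=O)O | intermediate
8 | (2S,3S)-3-[4-(benzyloxy)-3-methoxybenzyl]-4-hydroxy-2-(hydroxymethyl)butanoic acid (formed in the flask, first as its lithium salt) | OC[C@@H](C(=O)O)[C@@H](CO)Cc1ccc(OCc2ccccc2)c(OC)c1 | intermediate
9 | (3S,4S)-4-[4-(benzyloxy)-3-methoxybenzyl]-3-(hydroxymethyl)dihydrofuran-2(3H)-one (3,4-cis) | O=C1OC[C@@H](Cc2ccc(OCc3ccccc3)c(OC)c2)[C@H]1CO | intermediate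
10 | 4-(benzyloxy)benzoyl chloride | O=C(Cl)c1ccc(OCc2ccccc2)cc1 | starting material
11 | {(3S,4S)-4-[4-(benzyloxy)-3-methoxybenzyl]-2-oxotetrahydrofuran-3-yl}methyl 4-(benzyloxy)benzoate (3,4-cis) | O=C1OC[C@@H](Cc2ccc(OCc3ccccc3)c(OC)c2)[C@H]1COC(=O)c1ccc(OCc2ccccc2)cc1 | intermediate
12 | {(3S,4S)-4-[4-(benzyloxy)-3-methoxybenzyl]-2-hydroxytetrahydrofuran-3-yl}methyl 4-(benzyloxy)benzoate (lactol, both C2 epimers, used crude) | OC1OC[C@@H](Cc2ccc(OCc3ccccc3)c(OC)c2)[C@H]1COC(=O)c1ccc(OCc2ccccc2)cc1 | intermediate
13 | {(3S,4S)-2-(acetyloxy)-4-[4-(benzyloxy)-3-methoxybenzyl]tetrahydrofuran-3-yl}methyl 4-(benzyloxy)benzoate (both C2 epimers) | CC(=O)OC1OC[C@@H](Cc2ccc(OCc3ccccc3)c(OC)c2)[C@H]1COC(=O)c1ccc(OCc2ccccc2)cc1 | intermediate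
14 | {(3S,4S)-4-[4-(benzyloxy)-3-methoxybenzyl]-2-bromotetrahydrofuran-3-yl}methyl 4-(benzyloxy)benzoate (made in the flask) | BrC1OC[C@@H](Cc2ccc(OCc3ccccc3)c(OC)c2)[C@H]1COC(=O)c1ccc(OCc2ccccc2)cc1 | intermediate
15 | [4-(benzyloxy)-3-methoxyphenyl]lithium (made in the flask) | [Li]c1ccc(OCc2ccccc2)c(OC)c1 | intermediate
16 | [4-(benzyloxy)-3-methoxyphenyl]zinc bromide (made in the flask) | COc1cc([Zn]Br)ccc1OCc1ccccc1 | intermediate
17 | {(2R,3S,4S)-4-[4-(benzyloxy)-3-methoxybenzyl]-2-[4-(benzyloxy)-3-methoxyphenyl]tetrahydrofuran-3-yl}methyl 4-(benzyloxy)benzoate | COc1cc(C[C@@H]2CO[C@@H](c3ccc(OCc4ccccc4)c(OC)c3)[C@@H]2COC(=O)c2ccc(OCc3ccccc3)cc2)ccc1OCc1ccccc1 | intermediate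
18 | agastinol, {(2R,3S,4S)-4-(4-hydroxy-3-methoxybenzyl)-2-(4-hydroxy-3-methoxyphenyl)tetrahydrofuran-3-yl}methyl 4-hydroxybenzoate | COc1cc(C[C@@H]2CO[C@@H](c3ccc(O)c(OC)c3)[C@@H]2COC(=O)c2ccc(O)cc2)ccc1O | target

Total step count: 8. Longest linear sequence: 8 steps (from 1 and 2 to 18).

Steps most likely to fail

Step 7 (key step). The aryl group may be transferred to the hindered face, the oxocarbenium ion may lose HBr to the 2,3-dihydrofuran faster than the C–C bond forms, or the aryl group may add at the bridging ester carbon. The fallback sets out from lactone 9 and comes back at 17. Lactone 9 would be reduced with i-Bu2AlH (CH2Cl2, −78 °C, aqueous KNaC4H4O6 work-up) to the lactol diol F1. An excess of Grignard reagent 5, prepared as in step 2 (THF, 0 °C), should open it to triol F2 as a mixture of carbinol epimers. Camphorsulfonic acid in CH2Cl2 would then ionise the benzylic alcohol, and the hydroxyl on the former C5 closes the five-membered ring under thermodynamic control to the 2,3-trans alcohol F3. Acylation of its primary hydroxyl with 10 (pyridine, DMAP) gives 17.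

Step 6. The borane may attack the aryl ester as well as the lactone, the aroyl group may migrate from the primary oxygen to the anomeric oxygen of the lactol, or the lactol may open to the β-acyloxy aldehyde and eliminate or epimerise at C3. The fallback sets out from lactone 9 and comes back at bromide 14. Lactone 9 would be reduced with i-Bu2AlH before any ester is in place, which gives the lactol diol F1. MeOH with pyridinium p-toluenesulfonate should turn it into methyl acetal F4, and acylation of its primary hydroxyl with 10 (pyridine, DMAP) gives methyl acetal ester F5. Me3SiBr in CH2Cl2 turns F5 into bromide 14, which is taken on with arylzinc bromide 16 as in step 7.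

Step 4. Reduction of the lactone carbonyl next to a carboxylate may be sluggish, borane formed in the flask may attack the carboxyl group, or C3 may epimerise by enolisation at the aldehyde stage. The fallback sets out from acid 7 and comes back at 9. Decarboxylative methylenation of 7 (aqueous CH2O, Et2NH, then AcOH/NaOAc, warm) should give methylene lactone F6. Conjugate borylation (B2pin2, CuCl, NaOt-Bu, Xantphos, MeOH, THF) places boron on the exocyclic carbon, and protonation of the enolate on the face away from the C4 benzyl group should favour the cis boronate F7; the trans epimer would be removed by chromatography. Oxidation with NaBO3 in THF–H2O gives 9.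

Further compounds

F1 | step 7 | (3S,4S)-4-[4-(benzyloxy)-3-methoxybenzyl]-3-(hydroxymethyl)tetrahydrofuran-2-ol (lactol diol, both C2 epimers) | OC1OC[C@@H](Cc2ccc(OCc3ccccc3)c(OC)c2)[C@H]1CO
F2 | step 7 | (2S,3S)-2-[4-(benzyloxy)-3-methoxybenzyl]-3-{[4-(benzyloxy)-3-methoxyphenyl](hydroxy)methyl}butane-1,4-diol (carbinol epimers) | OC(c1ccc(OCc2ccccc2)c(OC)c1)[C@H](CO)[C@@H](CO)Cc1ccc(OCc2ccccc2)c(OC)c1
F3 | step 7 | {(2R,3S,4S)-4-[4-(benzyloxy)-3-methoxybenzyl]-2-[4-(benzyloxy)-3-methoxyphenyl]tetrahydrofuran-3-yl}methanol | COc1cc(C[C@@H]2CO[C@@H](c3ccc(OCc4ccccc4)c(OC)c3)[C@@H]2CO)ccc1OCc1ccccc1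
F4 | step 6 | {(3S,4S)-4-[4-(benzyloxy)-3-methoxybenzyl]-2-methoxytetrahydrofuran-3-yl}methanol (both C2 epimers) | COC1OC[C@@H](Cc2ccc(OCc3ccccc3)c(OC)c2)[C@H]1CO
F5 | step 6 | {(3S,4S)-4-[4-(benzyloxy)-3-methoxybenzyl]-2-methoxytetrahydrofuran-3-yl}methyl 4-(benzyloxy)benzoate (both C2 epimers) | COC1OC[C@@H](Cc2ccc(OCc3ccccc3)c(OC)c2)[C@H]1COC(=O)c1ccc(OCc2ccccc2)cc1
F6 | step 4 | (S)-4-[4-(benzyloxy)-3-methoxybenzyl]-3-methylidenedihydrofuran-2(3H)-one | C=C1C(=O)OC[C@H]1Cc1ccc(OCc2ccccc2)c(OC)c1
F7 | step 4 | (3R,4S)-4-[4-(benzyloxy)-3-methoxybenzyl]-3-[(4,4,5,5-tetramethyl-1,3,2-dioxaborolan-2-yl)methyl]dihydrofuran-2(3H)-one (3,4-cis) | O=C1OC[C@@H](Cc2ccc(OCc3ccccc3)c(OC)c2)[C@H]1CB1OC(C)(C)C(C)(C)O1
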